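**Retrosynthetic overview**
- Feature: the quinone ring C1(=O)–C2(OH)=C3(C1′)–C4(=O) is a four-carbon chain with oxygen on C1, C2 and C4, which is the carbon–oxygen pattern of squaric acid. It is fused at C4a/C8a to a benzene ring with OMe on C5, C6 and C8 and hydrogen only on C7, so the two fusion sites are not equivalent.
- End game: the C2′ acetate and the free C2–OH are set last, from the quinone that carries C2–OiPr and C2′–OTBS.
- Key disconnection C4–C4a: naphthalene-1,4-diol ⇒ 4-aryl-4-hydroxycyclobutenone. The four-membered ring is opened and the six-membered quinone ring is closed. This is the only ring formed, since the benzene and cyclobutene rings are bought.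
- C1–C8a: cyclobutenone ⇒ 2,4,5-trimethoxyphenyllithium + 3-alkyl-4-isopropoxycyclobutenedione. C3–C1′: the dione ⇒ diisopropyl squarate + the O,C-dilithio reagent from (S)-propylene oxide, which brings in the C2′ stereocentre.

Key step: step 6

Remark on notation: C1–C8a are the naphthoquinone locants of the target and C1′–C3′ are the side chain. The ring carbinol carbon in 6, 7, 12 and 13 forms as both epimers and is drawn undefined because it ends sp2.

**Step 1**
Reactants: 1 (S)-propylene oxide [(S)-2-methyloxirane]
Product: 2 (S)-1-chloropropan-2-ol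
Conditions: LiCl, AcOH, THF, 0 °C → rt
Reagents that add atoms: lithium chloride, [Li+].[Cl-]
Why: Acid-assisted SN2 opening of a terminal epoxide by chloride (halohydrin formation) occurs at the unhindered CH2, so the C–O bond at the stereocentre is never broken and the S configuration is kept.

**Step 2**
Reactants: 2 (S)-1-chloropropan-2-ol; 3 diisopropyl squarate (3,4-diisopropoxycyclobut-3-ene-1,2-dione)
Product: 7 4-hydroxy-4-[(S)-2-hydroxypropyl]-2,3-diisopropoxycyclobut-2-en-1-one (both C4 epimers), via lithium (S)-1-chloropropan-2-olate 4 (not isolated), via (S)-1-lithio-2-(lithiooxy)propane 5 (not isolated), via dilithium dialkoxide of the adduct 6 (not isolated)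
Conditions: n-BuLi (1 equiv), THF, −78 °C; Li naphthalenide (2 equiv, added until the green colour just persists), −78 °C; 3, THF, −78 °C; AcOH, −78 °C
Reagents that add atoms: none
Why: Deprotonation followed by reductive chlorine–lithium exchange with the arene radical anion gives a β-oxido alkyllithium that resists β-elimination at −78 °C because oxide is a very poor leaving group, and this hard nucleophile adds 1,2 to one of the two equivalent squarate carbonyls (organolithium addition to a squarate ester) without involving C2′.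

**Step 3**
Reactants: 7 4-hydroxy-4-[(S)-2-hydroxypropyl]-2,3-diisopropoxycyclobut-2-en-1-one
Product: 8 3-[(S)-2-hydroxypropyl]-4-isopropoxycyclobut-3-ene-1,2-dione
Conditions: conc. HCl (cat.), CH2Cl2, rt
Reagents that add atoms: none
Why: Acid-catalysed ionisation of the tertiary allylic alcohol, recapture of the released water at the distal alkoxy-stabilised carbon and loss of propan-2-ol is the standard transposition of squarate adducts to alkyl(alkoxy)cyclobutenediones, and a fused five-membered cyclic ether from the side-chain hydroxyl is disfavoured by the wide external angles of the cyclobutene C=C.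

**Step 4**
Reactants: 8 3-[(S)-2-hydroxypropyl]-4-isopropoxycyclobut-3-ene-1,2-dione
Product: 9 3-[(S)-2-(tert-butyldimethylsilyloxy)propyl]-4-isopropoxycyclobut-3-ene-1,2-dione
Conditions: TBSOTf, 2,6-lutidine, CH2Cl2, −78 °C
Reagents that add atoms: tert-butyldimethylsilyl triflate, CC(C)(C)[Si](C)(C)OS(=O)(=O)C(F)(F)F
Why: Silyl ether formation with a silyl triflate and a hindered base masks the alcohol, which would otherwise consume aryllithium and later trap the ketene as a lactone, and it avoids nucleophilic amines that displace alkoxide from cyclobutenediones.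

**Step 5**
Reactants: 9 3-[(S)-2-(tert-butyldimethylsilyloxy)propyl]-4-isopropoxycyclobut-3-ene-1,2-dione; 10 1-bromo-2,4,5-trimethoxybenzene
Product: 13 4-hydroxy-3-isopropoxy-2-[(S)-2-(tert-butyldimethylsilyloxy)propyl]-4-(2,4,5-trimethoxyphenyl)cyclobut-2-en-1-one (both C4 epimers), via 2,4,5-trimethoxyphenyllithium 11 (not isolated), via lithium alkoxide of the adduct 12 (not isolated)
Conditions: 10, n-BuLi, THF, −78 °C; cannulated into 9, THF, −78 °C; AcOH, −78 °C
Reagents that add atoms: none
Why: After bromine–lithium exchange the aryllithium adds 1,2 to the carbonyl flanked by C–OiPr, which is ketone-like, and not to the carbonyl flanked by C–alkyl, which is deactivated as the vinylogous ester of the isopropoxy group, so the aryl-bearing carbon ends next to the alkoxy carbon (future C8a–C1–C2), and the new carbinol centre needs no control.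

**Step 6**
Reactants: 13 4-hydroxy-3-isopropoxy-2-[(S)-2-(tert-butyldimethylsilyloxy)propyl]-4-(2,4,5-trimethoxyphenyl)cyclobut-2-en-1-one
Product: 16 2-isopropoxy-3-[(S)-2-(tert-butyldimethylsilyloxy)propyl]-5,6,8-trimethoxynaphthalene-1,4-diol, via aryl vinylketene 14 (not isolated), via C4a-H dienone 15 (not isolated)
Conditions: p-xylene (degassed, ca. 0.02 M), reflux (138 °C), Ar
Reagents that add atoms: none
Why: On heating, the ring bond between the carbonyl carbon and the carbinol carbon breaks in a thermally allowed conrotatory 4π opening, and because donor substituents prefer outward rotation the OH turns away, so vinylketene 14 forms with its aryl group cis to the ketene arm. The ketene carbon (future C4) then bonds to aryl carbon C6 (future C4a) in a disrotatory 6π electrocyclisation of the ketene C=C, enol C=C and arene C=C, which closes the six-membered quinone ring as dienone 15, and enolisation restores the benzene ring to give 16. This is the Moore rearrangement of 4-aryl-4-hydroxycyclobutenones, which is established for electron-rich aryl groups and for 2-alkyl-3-alkoxy substitution. No stereocentre is created: the carbinol carbon and the transient C4a–H centre both end sp2, and C2′ sits away from every reacting atom under neutral conditions and keeps the S configuration. The step needs closure on the side of the vicinal dimethoxy pair, which is secured because aryl C2 carries methoxy and only C6 carries hydrogen, while the order C1–C2(OiPr)–C3(alkyl)–C4 was fixed in step 5. The silyl ether keeps the side-chain oxygen from adding to the ketene (five-membered lactone), and dilution with exclusion of air holds back ketene dimerisation and premature oxidation.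

**Step 7**
Reactants: 16 2-isopropoxy-3-[(S)-2-(tert-butyldimethylsilyloxy)propyl]-5,6,8-trimethoxynaphthalene-1,4-diol (used crude)
Product: 17 2-isopropoxy-3-[(S)-2-(tert-butyldimethylsilyloxy)propyl]-5,6,8-trimethoxy-1,4-naphthoquinone
Conditions: Ag2O, Et2O, rt
Reagents that add atoms: none
Why: Silver(I) oxide oxidation of a 1,4-hydroquinone is a mild neutral two-electron process that should leave the silyl ether, the isopropyl ether and the methoxy-substituted ring untouched.

**Step 8**
Reactants: 17 2-isopropoxy-3-[(S)-2-(tert-butyldimethylsilyloxy)propyl]-5,6,8-trimethoxy-1,4-naphthoquinone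
Product: 19 2-hydroxy-3-[(S)-2-(tert-butyldimethylsilyloxy)propyl]-5,6,8-trimethoxy-1,4-naphthoquinone, via sodium quinone-2-olate 18 (not isolated)
Conditions: NaOH (aq), i-PrOH–THF, 40 °C, Ar; then 1 M HCl, 0 °C
Reagents that add atoms: sodium hydroxide, [Na+].[OH-]
Why: Hydroxide adds to C2 and expels isopropoxide (addition–elimination, saponification of a vinylogous ester), the delocalised anion formed stops further attack and lowers the acidity of C1′–H, the secondary TBS ether tolerates aqueous base, and propan-2-ol as cosolvent makes any alkoxide exchange degenerate.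

**Step 9**
Reactants: 19 2-hydroxy-3-[(S)-2-(tert-butyldimethylsilyloxy)propyl]-5,6,8-trimethoxy-1,4-naphthoquinone
Product: 20 2-hydroxy-3-[(S)-2-hydroxypropyl]-5,6,8-trimethoxy-1,4-naphthoquinone
Conditions: HF·pyridine, pyridine, THF, 0 °C → rt
Reagents that add atoms: none
Why: Fluoride-driven Si–O cleavage under buffered conditions frees the alcohol with the C2′–O bond intact, and placing it after step 8 avoids intramolecular displacement of isopropoxide at C2 by the free alcohol (dihydrofuran formation).

**Step 10**
Reactants: 20 2-hydroxy-3-[(S)-2-hydroxypropyl]-5,6,8-trimethoxy-1,4-naphthoquinone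
Product: 22 (S)-1-(3-hydroxy-5,7,8-trimethoxy-1,4-dioxo-1,4-dihydronaphthalen-2-yl)propan-2-yl acetate (= 3-[(S)-2-acetoxypropyl]-2-hydroxy-5,6,8-trimethoxy-1,4-naphthoquinone; the target), via C2/C2′ diacetate 21 (not isolated)
Conditions: Ac2O, pyridine, DMAP (cat.), CH2Cl2, 0 °C; then MeOH, 0 °C → rt
Reagents that add atoms: acetic anhydride, CC(=O)OC(C)=O
Why: DMAP-catalysed acylation esterifies both hydroxyls, and the C2 enol acetate, a vinylogous mixed anhydride, then hands its acetyl group to methanol under the same nucleophilic catalysis while the secondary alkyl acetate is inert (chemoselective transesterification).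

**Compound list**
1 | (S)-propylene oxide | C[C@H]1CO1 | starting material
2 | (S)-1-chloropropan-2-ol | ClC[C@H](C)O | intermediate
3 | diisopropyl squarate | CC(C)OC1=C(OC(C)C)C(=O)C1=O | starting material
4 | lithium (S)-1-chloropropan-2-olate | ClC[C@H](C)O[Li] | intermediate
5 | (S)-1-lithio-2-(lithiooxy)propane | [Li]C[C@H](C)O[Li] | intermediate
6 | dilithium dialkoxide of adduct 7 | O=C1C(OC(C)C)=C(OC(C)C)C1(O[Li])C[C@H](C)O[Li] | intermediate
7 | 4-hydroxy-4-[(S)-2-hydroxypropyl]-2,3-diisopropoxycyclobut-2-en-1-one | O=C1C(OC(C)C)=C(OC(C)C)C1(O)C[C@H](C)O | intermediate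
8 | 3-[(S)-2-hydroxypropyl]-4-isopropoxycyclobut-3-ene-1,2-dione | O=C1C(=O)C(OC(C)C)=C1C[C@H](C)O | intermediate
9 | 3-[(S)-2-(tert-butyldimethylsilyloxy)propyl]-4-isopropoxycyclobut-3-ene-1,2-dione | O=C1C(=O)C(OC(C)C)=C1C[C@H](C)O[Si](C)(C)C(C)(C)C | intermediate
10 | 1-bromo-2,4,5-trimethoxybenzene | COc1cc(OC)c(Br)cc1OC | starting material
11 | 2,4,5-trimethoxyphenyllithium | COc1cc(OC)c([Li])cc1OC | intermediate
12 | lithium alkoxide of 13 | O=C1C(C[C@H](C)O[Si](C)(C)C(C)(C)C)=C(OC(C)C)C1(O[Li])c1cc(OC)c(OC)cc1OC | intermediate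
13 | 4-hydroxy-3-isopropoxy-2-[(S)-2-(tert-butyldimethylsilyloxy)propyl]-4-(2,4,5-trimethoxyphenyl)cyclobut-2-en-1-one | O=C1C(C[C@H](C)O[Si](C)(C)C(C)(C)C)=C(OC(C)C)C1(O)c1cc(OC)c(OC)cc1OC | intermediate
14 | 4-hydroxy-3-isopropoxy-2-[(S)-2-(tert-butyldimethylsilyloxy)propyl]-4-(2,4,5-trimethoxyphenyl)buta-1,3-dien-1-one, aryl cis to the ketene arm | O=C=C(C[C@H](C)O[Si](C)(C)C(C)(C)C)/C(OC(C)C)=C(/O)c1cc(OC)c(OC)cc1OC | intermediate
15 | C4a-H dienone (4a-H keto tautomer of 16, C4a undefined) | O=C1C(C[C@H](C)O[Si](C)(C)C(C)(C)C)=C(OC(C)C)C(O)=C2C(OC)=CC(OC)=C(OC)C12 | intermediate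
16 | 2-isopropoxy-3-[(S)-2-(tert-butyldimethylsilyloxy)propyl]-5,6,8-trimethoxynaphthalene-1,4-diol | COc1cc(OC)c2c(O)c(OC(C)C)c(C[C@H](C)O[Si](C)(C)C(C)(C)C)c(O)c2c1OC | intermediate
17 | 2-isopropoxy-3-[(S)-2-(tert-butyldimethylsilyloxy)propyl]-5,6,8-trimethoxy-1,4-naphthoquinone | COc1cc(OC)c2c(c1OC)C(=O)C(C[C@H](C)O[Si](C)(C)C(C)(C)C)=C(OC(C)C)C2=O | intermediate
18 | sodium salt of 19 (quinone-2-olate) | COc1cc(OC)c2c(c1OC)C(=O)C(C[C@H](C)O[Si](C)(C)C(C)(C)C)=C([O-])C2=O.[Na+] | intermediate
19 | 2-hydroxy-3-[(S)-2-(tert-butyldimethylsilyloxy)propyl]-5,6,8-trimethoxy-1,4-naphthoquinone | COc1cc(OC)c2c(c1OC)C(=O)C(C[C@H](C)O[Si](C)(C)C(C)(C)C)=C(O)C2=O | intermediate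
20 | 2-hydroxy-3-[(S)-2-hydroxypropyl]-5,6,8-trimethoxy-1,4-naphthoquinone | COc1cc(OC)c2c(c1OC)C(=O)C(C[C@H](C)O)=C(O)C2=O | intermediate
21 | 2-acetoxy-3-[(S)-2-acetoxypropyl]-5,6,8-trimethoxy-1,4-naphthoquinone | COc1cc(OC)c2c(c1OC)C(=O)C(C[C@H](C)OC(C)=O)=C(OC(C)=O)C2=O | intermediate
22 | 3-[(S)-2-acetoxypropyl]-2-hydroxy-5,6,8-trimethoxy-1,4-naphthoquinone | COc1cc(OC)c2c(c1OC)C(=O)C(C[C@H](C)OC(C)=O)=C(O)C2=O | target

**Total step count:** 10. **Longest linear sequence:** 10 steps (1 → 22). Compounds 3 and 10 are bought and enter at steps 2 and 5.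

**Steps most likely to fail**

**Step 6.**
- Closure at aryl C6 may be slowed by the flanking methoxy group and by the twist of the ortho-methoxyaryl group, which leaves the ketene time for proton transfer or dimerisation.
- The free, very electron-rich hydroquinone may also degrade at reflux.
- The fallback sets out from lithium alkoxide 12 and comes back at quinone 17.
- Instead of being protonated, 12 is methylated in the flask with methyl triflate to 2-[(S)-2-(tert-butyldimethylsilyloxy)propyl]-3-isopropoxy-4-methoxy-4-(2,4,5-trimethoxyphenyl)cyclobut-2-en-1-one F1.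
- Thermolysis of this protected carbinol (methoxy also rotates outward) ends at the isolable monomethyl ether 2-[(S)-2-(tert-butyldimethylsilyloxy)propyl]-3-isopropoxy-4,5,7,8-tetramethoxynaphthalen-1-ol F2, so no free hydroquinone or enol OH is present during heating.
- A separate oxidative demethylation of the 4-methoxy-1-naphthol unit with PhI(OAc)2 in aqueous MeCN gives 17. This oxidant engages the free phenol ring and not the 5,8-dimethoxy ring.

**Step 2.**
- Local warming may cause β-elimination of lithium oxide from 5.
- Residual radical anion or the alkyllithium may transfer an electron to the easily reduced squarate.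
- The side-chain alkoxide may attack the vinylogous ester.
- The fallback sets out from 3 and comes back at target 22. It forms the C3–C1′ bond last, with a radical instead of a carbanion.
- Compound 3 is reduced with LiAlH(Ot-Bu)3 to 4-hydroxy-2,3-diisopropoxycyclobut-2-en-1-one F3, and catalytic HCl converts this to 3-isopropoxycyclobut-3-ene-1,2-dione F4.
- Aryllithium 11 adds to the carbonyl next to C–OiPr to give 4-hydroxy-3-isopropoxy-4-(2,4,5-trimethoxyphenyl)cyclobut-2-en-1-one F5.
- The same thermal ring expansion gives 2-isopropoxy-5,6,8-trimethoxynaphthalene-1,4-diol F6, and Ag2O gives 2-isopropoxy-5,6,8-trimethoxy-1,4-naphthoquinone F7.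
- Aqueous NaOH then gives 2-hydroxy-5,6,8-trimethoxy-1,4-naphthoquinone F8.
- (S)-3-Acetoxybutanoic acid F9 is made from commercial (S)-3-hydroxybutanoic acid and acetic anhydride.
- F9 is decarboxylated with AgNO3 (cat.)/(NH4)2S2O8 in MeCN–H2O (Kochi–Anderson radical alkylation of a hydroxyquinone).
- The primary β-acetoxyalkyl radical does not fragment and leaves its stereocentre untouched. It adds to C3, the only free quinone carbon, and gives 22 directly.

**Step 5.**
- The basic aryllithium may deprotonate C1′–H (γ to the free carbonyl), with subsequent loss of silanolate.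
- Some attack at the vinylogous ester carbonyl may also occur.
- The fallback sets out from alcohol 8 and comes back at 13. It reverses the order of protection and arylation.
- Compound 8 is treated with two equivalents of 11 at −78 °C.
- The first equivalent turns the hydroxyl into a lithium alkoxide that cannot leave, so any C1′ deprotonation is harmless and is undone on quench.
- The second equivalent adds to the carbonyl next to C–OiPr to give 4-hydroxy-2-[(S)-2-hydroxypropyl]-3-isopropoxy-4-(2,4,5-trimethoxyphenyl)cyclobut-2-en-1-one F10.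
- Selective silylation of the secondary over the tertiary hydroxyl (TBSCl, imidazole, DMF) gives 13.

**Further compounds**
F1 | step 6 | 2-[(S)-2-(tert-butyldimethylsilyloxy)propyl]-3-isopropoxy-4-methoxy-4-(2,4,5-trimethoxyphenyl)cyclobut-2-en-1-one | O=C1C(C[C@H](C)O[Si](C)(C)C(C)(C)C)=C(OC(C)C)C1(OC)c1cc(OC)c(OC)cc1OC
F2 | step 6 | 2-[(S)-2-(tert-butyldimethylsilyloxy)propyl]-3-isopropoxy-4,5,7,8-tetramethoxynaphthalen-1-ol | COc1cc(OC)c2c(OC)c(OC(C)C)c(C[C@H](C)O[Si](C)(C)C(C)(C)C)c(O)c2c1OC
F3 | step 2 | 4-hydroxy-2,3-diisopropoxycyclobut-2-en-1-one | O=C1C(OC(C)C)=C(OC(C)C)C1O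
F4 | step 2 | 3-isopropoxycyclobut-3-ene-1,2-dione | O=C1C=C(OC(C)C)C1=O
F5 | step 2 | 4-hydroxy-3-isopropoxy-4-(2,4,5-trimethoxyphenyl)cyclobut-2-en-1-one | O=C1C=C(OC(C)C)C1(O)c1cc(OC)c(OC)cc1OC
F6 | step 2 | 2-isopropoxy-5,6,8-trimethoxynaphthalene-1,4-diol | COc1cc(OC)c2c(O)c(OC(C)C)cc(O)c2c1OC
F7 | step 2 | 2-isopropoxy-5,6,8-trimethoxy-1,4-naphthoquinone | COc1cc(OC)c2c(c1OC)C(=O)C=C(OC(C)C)C2=O
F8 | step 2 | 2-hydroxy-5,6,8-trimethoxy-1,4-naphthoquinone | COc1cc(OC)c2c(c1OC)C(=O)C=C(O)C2=O
F9 | step 2 | (S)-3-acetoxybutanoic acid | OC(=O)C[C@H](C)OC(C)=O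
F10 | step 5 | 4-hydroxy-2-[(S)-2-hydroxypropyl]-3-isopropoxy-4-(2,4,5-trimethoxyphenyl)cyclobut-2-en-1-one | O=C1C(C[C@H](C)O)=C(OC(C)C)C1(O)c1cc(OC)c(OC)cc1OC
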